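## Retrosynthetic overview
1. Cut one C3–CH2Ar bond last. It is made by a visible-light photoredox deoxygenative coupling of cis-4-(3,4-dimethoxybenzyl)tetrahydrofuran-3-ol with veratraldehyde N-tosylhydrazone, in which the ring radical adds anti to the resident benzyl group.
2. The only ring, the tetrahydrofuran, is closed before that step by cyclodehydration of a 1,2,4-triol (C–O bond).
3. The triol comes from exhaustive reduction of a 3-benzylated malate. The first C–CH2Ar bond is made by Fráter–Seebach alkylation of dimethyl (S)-malate.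
4. Stereochemical relay: the malate carbinol centre sets C4, and C4 sets C3. The carbinol centre is erased in the last step, so natural (S)-malate gives the (3R,4R) product.

Assumption: 3,4-dimethoxybenzyl bromide 2 and benzoxazolium salt 10 are bought as catalogue items, and 2 is stored cold and used promptly.

## Route

Step 1
Reactants: 1 dimethyl (S)-malate; 2 3,4-dimethoxybenzyl bromide
Product: 4 dimethyl (2S,3R)-3-(3,4-dimethoxybenzyl)-2-hydroxybutanedioate, via dilithium alkoxide-enolate 3 (not isolated)
Conditions: LiN(SiMe3)2 (2.1 equiv), THF, −78 °C, 1 h; 2 (1.2 equiv), −78 → −10 °C, 14 h; AcOH quench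
Reagents that add atoms: none
Why: Fráter–Seebach alkylation, in which the lithium-chelated alkoxide-enolate 3 is attacked by the benzylic bromide on the face away from the ester on the carbinol carbon, giving the anti (2S,3R) product in about 9:1 dr; the minor syn isomer is removed by chromatography here, or as the trans alcohol after step 3.

Step 2
Reactants: 4 dimethyl (2S,3R)-3-(3,4-dimethoxybenzyl)-2-hydroxybutanedioate
Product: 5 (2S,3S)-3-(3,4-dimethoxybenzyl)butane-1,2,4-triol
Conditions: LiAlH4 (3 equiv), THF, 0 °C → reflux, 3 h; H2O/aq NaOH work-up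
Reagents that add atoms: none
Why: Exhaustive hydride reduction of both esters touches neither stereocentre, and the C3 descriptor changes from R to S only because the CIP ranking of its neighbours changes.

Step 3
Reactants: 5 (2S,3S)-3-(3,4-dimethoxybenzyl)butane-1,2,4-triol
Product: 6 (3S,4S)-4-(3,4-dimethoxybenzyl)tetrahydrofuran-3-ol (cis)
Conditions: Amberlyst 15 (H+ form), 1,4-dioxane, 100 °C, 16 h
Reagents that add atoms: none
Why: Acid-catalysed cyclodehydration (5-exo-tet SN2 of one primary hydroxyl on the other, protonated, primary carbinol), as in the conversion of butane-1,2,4-triol into 3-hydroxytetrahydrofuran; only a primary C–O bond breaks, so both stereocentres are retained and the anti malate maps onto the cis ring.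

Step 4
Reactants: 7 3,4-dimethoxybenzaldehyde (veratraldehyde); 8 p-toluenesulfonyl hydrazide
Product: 9 (E)-N'-(3,4-dimethoxybenzylidene)-4-methylbenzenesulfonohydrazide
Conditions: MeOH, rt, 2 h; product filtered off
Reagents that add atoms: none
Why: Simple hydrazone condensation that gives the crystalline E isomer and creates no stereocentre.

Step 5
Reactants: 6 (3S,4S)-4-(3,4-dimethoxybenzyl)tetrahydrofuran-3-ol; 9 (E)-N'-(3,4-dimethoxybenzylidene)-4-methylbenzenesulfonohydrazide; 10 5,7-di-tert-butyl-3-phenylbenzo[d]oxazol-3-ium tetrafluoroborate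
Product: 14 (3R,4R)-3,4-bis(3,4-dimethoxybenzyl)tetrahydrofuran, via 2-alkoxybenzoxazoline 11 (not isolated), via sulfonylhydrazide 12 (not isolated), via diazene 13 (not isolated)
Conditions: (a) 10 (1.2 equiv), pyridine (1.2 equiv), MTBE, rt, 15 min, filter; (b) 9 (1.5 equiv), [Ir(ppy)2(dtbbpy)]PF6 (2 mol%), quinuclidine (0.5 equiv), MTBE/DMA 1:1, 450 nm LEDs, rt, 16 h; (c) Cs2CO3 (3 equiv), MeOH, 60 °C, 3 h
Reagents that add atoms: none
Why: Proposed new method: alcohol 6 condenses with 10 to give aminal 11, which the excited trivalent iridium photocatalyst oxidises at nitrogen (about +0.7 V, mild enough to spare the veratryl rings); loss of the aminal proton to quinuclidine and β-scission of the C–O bond release the benzoxazolone and the nucleophilic tetrahydrofuran-3-yl radical, erasing the carbinol centre; this planar radical adds to the electrophilic C=N carbon of 9 on the ring face anti to the C4 arylmethyl group (1,2-induction as for 2-substituted cyclopentyl radicals, trans:cis of about 8:1 or better expected), and the cis by-product is an achiral meso compound that is removed by chromatography and cannot lower the ee; the hydrazinyl radical is reduced by the divalent iridium state and protonated by quinuclidinium (or abstracts the aminal hydrogen of 11 in a chain) to give 12, whose benzylic epimers are irrelevant, and Cs2CO3 then expels sulfinate to give diazene 13, which loses N2 and leaves the CH2 group; keeping stage (b) only weakly basic avoids oxidation of the hydrazone anion; the closest known reaction types are the deoxygenative Giese addition of benzoxazolium-activated alcohols to electron-poor alkenes and the addition of acid- or C–H-derived alkyl radicals to N-sulfonylhydrazones followed by Caglioti/Wolff–Kishner-type fragmentation, and to my knowledge their merger on a secondary alcohol as a stereocentre-rewriting step has not been described.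

## Compound list
1 | dimethyl (S)-malate | COC(=O)C[C@H](O)C(=O)OC | starting material
2 | 3,4-dimethoxybenzyl bromide | COc1ccc(CBr)cc1OC | starting material
3 | dilithium alkoxide-enolate of 1 (chelated, not isolated) | [Li+].[Li+].COC(=O)[C@@H]([O-])/C=C(\[O-])OC | intermediate
4 | dimethyl (2S,3R)-3-(3,4-dimethoxybenzyl)-2-hydroxybutanedioate | COC(=O)[C@@H](O)[C@@H](Cc1ccc(OC)c(OC)c1)C(=O)OC | intermediate
5 | (2S,3S)-3-(3,4-dimethoxybenzyl)butane-1,2,4-triol | OC[C@@H](O)[C@@H](Cc1ccc(OC)c(OC)c1)CO | intermediate
6 | (3S,4S)-4-(3,4-dimethoxybenzyl)tetrahydrofuran-3-ol (cis) | O[C@@H]1COC[C@@H]1Cc1ccc(OC)c(OC)c1 | intermediate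
7 | 3,4-dimethoxybenzaldehyde | COc1ccc(C=O)cc1OC | starting material
8 | p-toluenesulfonyl hydrazide | Cc1ccc(S(=O)(=O)NN)cc1 | starting material
9 | (E)-N'-(3,4-dimethoxybenzylidene)-4-methylbenzenesulfonohydrazide | COc1ccc(/C=N/NS(=O)(=O)c2ccc(C)cc2)cc1OC | intermediate
10 | 5,7-di-tert-butyl-3-phenylbenzo[d]oxazol-3-ium tetrafluoroborate | CC(C)(C)c1cc(C(C)(C)C)c2oc[n+](-c3ccccc3)c2c1.F[B-](F)(F)F | starting material
11 | 5,7-di-tert-butyl-2-{[(3S,4S)-4-(3,4-dimethoxybenzyl)tetrahydrofuran-3-yl]oxy}-3-phenyl-2,3-dihydrobenzo[d]oxazole (aminal epimers, not isolated) | CC(C)(C)c1cc(C(C)(C)C)c2OC(O[C@@H]3COC[C@@H]3Cc3ccc(OC)c(OC)c3)N(c3ccccc3)c2c1 | intermediate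
12 | N'-{(3,4-dimethoxyphenyl)[(3S,4R)-4-(3,4-dimethoxybenzyl)tetrahydrofuran-3-yl]methyl}-4-methylbenzenesulfonohydrazide (benzylic epimers, not isolated) | COc1ccc(C(NNS(=O)(=O)c2ccc(C)cc2)[C@H]2COC[C@@H]2Cc2ccc(OC)c(OC)c2)cc1OC | intermediate
13 | {(3,4-dimethoxyphenyl)[(3S,4R)-4-(3,4-dimethoxybenzyl)tetrahydrofuran-3-yl]methyl}diazene (not isolated) | COc1ccc(C(N=N)[C@H]2COC[C@@H]2Cc2ccc(OC)c(OC)c2)cc1OC | intermediate
14 | (3R,4R)-3,4-bis(3,4-dimethoxybenzyl)tetrahydrofuran | COc1ccc(C[C@H]2COC[C@@H]2Cc2ccc(OC)c(OC)c2)cc1OC | target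

## Step count and risks
Total step count: 5.
Longest linear sequence: 4 (steps 1, 2, 3 and 5).

**Step 5 (the new reaction).**
- Risks: the radical may add slowly to the electron-rich hydrazone, it may be quenched by hydrogen abstraction to give the simple deoxygenated ether, or the trans:cis ratio may be modest.
- Fallback (known chemistry) sets out from 6 and comes back at 14.
- Appel iodination of 6 (I2, PPh3, imidazole, toluene, 70 °C) proceeds with inversion and gives (3R,4S)-3-iodo-4-(3,4-dimethoxybenzyl)tetrahydrofuran F1.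
- Nickel-catalysed reductive acylation of this secondary iodide with bought 3,4-dimethoxybenzoyl chloride (NiCl2(dme), dtbbpy, Mn powder, DMA, rt) gives (3,4-dimethoxyphenyl)[(3R,4R)-4-(3,4-dimethoxybenzyl)tetrahydrofuran-3-yl]methanone F2.
- Any cis ketone is equilibrated to the more stable trans isomer with DBU. Only C3 is enolisable, so C4 and the ee are untouched.
- Hydrogenolysis of the electron-rich aryl ketone (H2, Pd/C, EtOH, catalytic HCl) turns C=O into CH2 and delivers 14.

**Step 1.**
- Risks: the bromide is labile, O-alkylation of the alkoxide can compete, and the anti and syn isomers may be hard to separate.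
- Fallback sets out from 1 (with 7 as electrophile) and comes back at 5. It replaces alkylation by aldol addition followed by hydrogenolysis.
- Dianion 3 is treated with the stable aldehyde 7 at −78 °C, and the same chelate controls the face at C3.
- The aldolate closes onto the neighbouring ester to give methyl (3S,4S)-2-(3,4-dimethoxyphenyl)-4-hydroxy-5-oxotetrahydrofuran-3-carboxylate F3 as a mixture of C2 epimers.
- Hydrogenolysis of the benzylic lactone C–O bond (H2, Pd/C, AcOH) removes that irrelevant centre and gives (2S,3R)-3-(3,4-dimethoxybenzyl)-2-hydroxy-4-methoxy-4-oxobutanoic acid F4.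
- LiAlH4 reduces F4 to triol 5.

**Step 3.**
- Risks: conversion may be incomplete, intermolecular ethers may form, or the acid may damage the electron-rich arene.
- Fallback sets out from 4 and comes back at 6. It forms the ring by lactonisation instead of etherification and bypasses 5.
- Chemoselective reduction of the α-hydroxy ester (BH3·SMe2, catalytic NaBH4, THF), followed by catalytic TFA, gives (3R,4S)-3-(3,4-dimethoxybenzyl)-4-hydroxydihydrofuran-2(3H)-one F5.
- iBu2AlH (2.2 equiv, CH2Cl2, −78 °C) gives the lactol (3R,4S)-3-(3,4-dimethoxybenzyl)tetrahydrofuran-2,4-diol F6 as a mixture of anomers.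
- Ionic reduction of the lactol (Et3SiH, BF3·OEt2, CH2Cl2, −78 → 0 °C) gives 6.

## Further compounds
F1 | step 5 | (3R,4S)-3-iodo-4-(3,4-dimethoxybenzyl)tetrahydrofuran | I[C@H]1COC[C@@H]1Cc1ccc(OC)c(OC)c1
F2 | step 5 | (3,4-dimethoxyphenyl)[(3R,4R)-4-(3,4-dimethoxybenzyl)tetrahydrofuran-3-yl]methanone | COc1ccc(C(=O)[C@H]2COC[C@@H]2Cc2ccc(OC)c(OC)c2)cc1OC
F3 | step 1 | methyl (3S,4S)-2-(3,4-dimethoxyphenyl)-4-hydroxy-5-oxotetrahydrofuran-3-carboxylate (C2 epimers) | O=C1[C@@H](O)[C@@H](C(O1)c2ccc(OC)c(OC)c2)C(=O)OC
F4 | step 1 | (2S,3R)-3-(3,4-dimethoxybenzyl)-2-hydroxy-4-methoxy-4-oxobutanoic acid | OC(=O)[C@@H](O)[C@@H](Cc1ccc(OC)c(OC)c1)C(=O)OC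
F5 | step 3 | (3R,4S)-3-(3,4-dimethoxybenzyl)-4-hydroxydihydrofuran-2(3H)-one | O1C[C@@H](O)[C@@H](Cc2ccc(OC)c(OC)c2)C1=O
F6 | step 3 | (3R,4S)-3-(3,4-dimethoxybenzyl)tetrahydrofuran-2,4-diol (anomers) | O1C[C@@H](O)[C@@H](Cc2ccc(OC)c(OC)c2)C1O
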